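**Plan**

- Retrosynthesis (labdane numbering): remove the C6 acetate; open the oxolane and lactone rings together (C13–O, C14–C15, C15–O16) to a triol; cut C11–C12 (epoxide opening) and C9=C11; then cut C2–C3 of ring A (ring-closing metathesis), C4–C5 (prenyl Grignard) and C10–C1 (allylation of a cyclic 1,3-dione).
- Forward: ring B comes from 2-methylcyclohexane-1,3-dione; ring A is closed onto it at C2–C3; C6 and C9 are then adjusted; the two heterocycles are formed last in one step.
- What makes the ring closure possible: C5 of ring B sits between two fully substituted carbons, C4 (gem-dimethyl) and C10 (angular methyl). They carry the vinyl arm (C3) and the allyl arm (C1–C2) on adjacent ring positions and press them together (Thorpe–Ingold), so six-membered ring A closes readily.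
- Stereochemistry: C10 from yeast desymmetrisation of the prochiral dione; C8 by equilibration (equatorial methyl, anti to C20); C5 by α-face hydroboration; C6 by α-face hydride delivery; C9 by α-face epoxidation; C13 in the alkoxypalladation.

Key step: step 6

Remark: bicyclic compounds are named on the labdane skeleton (C1 to C20); α is the face opposite the C20 methyl group; 11,12,13,14,15,16-hexanorlabdane is the decalin core carrying C17 to C20.

**Route**

Step 1
Reactants: 1 2-methylcyclohexane-1,3-dione; 2 allyl bromide
Product: 3 2-methyl-2-(prop-2-en-1-yl)cyclohexane-1,3-dione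
Conditions: NaOH (1 M aq), rt
Reagents that add atoms: allyl bromide (compound 2), C=CCBr
Why: C-alkylation of the cyclic β-diketone enolate should give the prochiral 2,2-disubstituted dione, with no stereocentre formed.

Step 2
Reactants: 3 2-methyl-2-(prop-2-en-1-yl)cyclohexane-1,3-dione
Product: 4 (2S,3S)-3-hydroxy-2-methyl-2-(prop-2-en-1-yl)cyclohexan-1-one
Conditions: baker's yeast (Saccharomyces cerevisiae), sucrose, H2O, 30 °C; chromatography to one diastereomer
Reagents that add atoms: none
Why: Enzymatic reduction of one of the two enantiotopic carbonyl groups (the classical yeast desymmetrisation of 2,2-disubstituted cyclohexane-1,3-diones) should fix the quaternary carbon, the future C10, as S under enzyme control; the carbinol centre is removed again in step 4.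

Step 3
Reactants: 4 (2S,3S)-3-hydroxy-2-methyl-2-(prop-2-en-1-yl)cyclohexan-1-one
Product: 5 (2S,3S)-3-hydroxy-2,6-dimethyl-2-(prop-2-en-1-yl)cyclohexan-1-one (both C6 epimers)
Conditions: LiN(iPr)2 (2.2 equiv), THF, DMPU, −78 °C; MeI (1.05 equiv), −78 to −40 °C; cold NH4Cl quench
Reagents that add atoms: iodomethane, CI
Why: The alkoxide enolate dianion (the ketone has only one α-CH2) should be C-methylated at the enolate carbon; the new centre (future C8) forms unselectively and is equilibrated in step 7.

Step 4
Reactants: 5 (2S,3S)-3-hydroxy-2,6-dimethyl-2-(prop-2-en-1-yl)cyclohexan-1-one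
Product: 6 (2S)-2,4-dimethyl-2-(prop-2-en-1-yl)cyclohexane-1,3-dione (both C4 epimers)
Conditions: Dess–Martin periodinane, NaHCO3, CH2Cl2, rt
Reagents that add atoms: none
Why: Dess–Martin oxidation should return the 1,3-dione, which is now chiral because the new methyl group tells the two carbonyl groups apart; the quaternary centre has no α-hydrogen and cannot racemise.

Step 5
Reactants: 6 (2S)-2,4-dimethyl-2-(prop-2-en-1-yl)cyclohexane-1,3-dione; 7 prenylmagnesium chloride
Product: 8 (2S)-3-hydroxy-2,6-dimethyl-3-(2-methylbut-3-en-2-yl)-2-(prop-2-en-1-yl)cyclohexan-1-one (epimers at C3 and C6)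
Conditions: Me2C=CHCH2MgCl (1.2 equiv), THF, −78 °C; AcOH quench at −78 °C
Reagents that add atoms: prenylmagnesium chloride (compound 7), CC(C)=CC[Mg]Cl
Why: The allylic Grignard reagent should add through its γ-terminus (six-membered SE2' transition state) to the less hindered carbonyl, the one flanked by CH2 and not by CH(CH3), giving the 1,1-dimethylallyl carbinol that carries C3, C4, C18 and C19; the carbinol configuration is immaterial because C5 becomes sp2 in step 7.

Step 6
Reactants: 8 (2S)-3-hydroxy-2,6-dimethyl-3-(2-methylbut-3-en-2-yl)-2-(prop-2-en-1-yl)cyclohexan-1-one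
Product: 10 (10S)-5-hydroxy-11,12,13,14,15,16-hexanorlabdan-9-one (epimers at C5 and C8), via (10S)-5-hydroxy-11,12,13,14,15,16-hexanorlabd-2-en-9-one 9 (not isolated)
Conditions: second-generation Grubbs catalyst RuCl2(=CHPh)(PCy3)(H2IMes) (5 mol %), ClCH2CH2Cl, 45 °C; then H2 (7 atm), 70 °C, same pot
Reagents that add atoms: none
Why: The ruthenium benzylidene should enter at the unhindered allyl terminus (C2), and the resulting alkylidene should undergo intramolecular [2+2] cycloaddition and cycloreversion with the neopentyl vinyl group (C3) through a ruthenacyclobutane, releasing ethylene (Chauvin mechanism). The closest known reaction type is ring-closing metathesis of 1,7-dienes with an allylic quaternary carbon to give 3,3-dimethylcyclohexenes. Ring A closes as a cyclohexene by alkene–alkene metathesis of the octa-1,7-diene unit, the new C2=C3 bond being endocyclic and the ring being annulated on ring B across C5–C10. No stereocentre is created: C10 comes from step 2, and both C5 epimers close and converge in step 7. The step needs ring closure to win over cross-metathesis and needs the hindered vinyl group to react; the gem-dimethyl group at C4 and the quaternary C10 hold the two arms on adjacent ring carbons, and loss of ethylene makes closure irreversible. Hydrogen is then admitted so that the same ruthenium charge, converted to a ruthenium hydride, should saturate C2=C3, the only alkene left.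

Step 7
Reactants: 10 (10S)-5-hydroxy-11,12,13,14,15,16-hexanorlabdan-9-one
Product: 11 (8R,10S)-11,12,13,14,15,16-hexanorlabd-5-en-9-one
Conditions: SOCl2, pyridine, 0 °C; then NaOMe (cat.), MeOH, rt
Reagents that add atoms: none
Why: E2 elimination of the tertiary chlorosulfite can only take a proton from C6 (C4 and C10 are quaternary), so a single alkene is expected; methoxide then equilibrates C8 to the equatorial 8α-methyl epimer, which avoids the 1,3-clash with the C20 methyl group.

Step 8
Reactants: 11 (8R,10S)-11,12,13,14,15,16-hexanorlabd-5-en-9-one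
Product: 12 (5S,6S,8R,10S)-11,12,13,14,15,16-hexanorlabdane-6α,9-diol (5α-H; either C9 epimer)
Conditions: BH3·THF (4 equiv), THF, 0 to 45 °C; then NaOH (3 M), H2O2 (30%), 0 °C to rt
Reagents that add atoms: hydrogen peroxide, OO
Why: Borane reduces the ketone and should add syn to the trisubstituted C5=C6 bond from the α-face, anti to the C20 methyl group (as with steroid 5-enes), placing boron on C6 and hydrogen on C5; oxidation with retention then gives the trans-fused 5α-H, 6α-OH compound.

Step 9
Reactants: 12 (5S,6S,8R,10S)-11,12,13,14,15,16-hexanorlabdane-6α,9-diol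
Product: 13 (5S,8R,10S)-11,12,13,14,15,16-hexanorlabdane-6,9-dione
Conditions: Dess–Martin periodinane (3 equiv), NaHCO3, CH2Cl2, rt
Reagents that add atoms: none
Why: Both secondary alcohols are oxidised; C5 and C8 are now α to carbonyl groups and should stay in the thermodynamically preferred trans-fused, 8-equatorial arrangement.

Step 10
Reactants: 13 (5S,8R,10S)-11,12,13,14,15,16-hexanorlabdane-6,9-dione
Product: 16 (5S,8R,10S)-12,13,14,15,16-pentanorlabd-9(11)-en-6-one, via 6-(tert-butyldimethylsilyloxy)-11,12,13,14,15,16-hexanorlabd-6-en-9-one 14 (not isolated), via 6-(tert-butyldimethylsilyloxy)-12,13,14,15,16-pentanorlabda-6,9(11)-diene 15 (not isolated)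
Conditions: LiN(iPr)2 (1.1 equiv), THF, −78 °C; TBSCl, DMPU, −78 to 0 °C; then Ph3P=CH2 (from Ph3PCH3Br, KOtBu), THF, 65 °C; then HCl (1 M), THF, rt
Reagents that add atoms: tert-butyldimethylsilyl chloride (silicon group present in 14 and 15 only), CC(C)(C)[Si](C)(C)Cl; methyltriphenylphosphonium bromide, C[P+](c1ccccc1)(c1ccccc1)c1ccccc1.[Br-]
Why: Kinetic deprotonation should occur at C7, the only unhindered α-CH2, so the C6 ketone is masked as its silyl enol ether and Wittig methylenation can then take place only at the doubly α-branched C9 ketone; acid work-up unmasks C6.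

Step 11
Reactants: 16 (5S,8R,10S)-12,13,14,15,16-pentanorlabd-9(11)-en-6-one
Product: 17 (5S,6R,8R,10S)-12,13,14,15,16-pentanorlabd-9(11)-en-6β-ol
Conditions: NaBH4, MeOH, −20 °C
Reagents that add atoms: none
Why: The β-face of the C6 carbonyl is blocked by the two syn-axial methyl groups (C19 on C4 and C20 on C10), so hydride should arrive from the α-face and give the axial 6β-alcohol, as is usual for 6-oxo steroids and labdanes.

Step 12
Reactants: 17 (5S,6R,8R,10S)-12,13,14,15,16-pentanorlabd-9(11)-en-6β-ol
Product: 18 (5S,6R,8R,9R,10S)-9α,11-epoxy-12,13,14,15,16-pentanorlabdan-6β-ol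
Conditions: mCPBA, NaHCO3, CH2Cl2, 0 °C
Reagents that add atoms: 3-chloroperoxybenzoic acid, OOC(=O)c1cccc(Cl)c1
Why: Prilezhaev epoxidation of the exocyclic alkene should occur from the α-face, because the β-face is screened by the adjacent axial C20 methyl group; this sets C9 with oxygen α and C11 β.

Step 13
Reactants: 18 (5S,6R,8R,9R,10S)-9α,11-epoxy-12,13,14,15,16-pentanorlabdan-6β-ol; 19 2-methylprop-2-en-1-ol
Product: 21 15-norlabd-13-ene-6β,9α,16-triol, via lithium 2-(lithiomethyl)prop-2-en-1-olate 20 (not isolated)
Conditions: 19, n-BuLi (2 equiv), TMEDA, Et2O–hexane, 0 °C to rt; then 18 (0.33 equiv), THF, 0 °C to rt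
Reagents that add atoms: 2-methylprop-2-en-1-ol (compound 19), CC(=C)CO; n-butyllithium (lithium present in 20 only), [Li]CCCC
Why: The symmetrical allyl dianion of methallyl alcohol should open the epoxide by SN2 attack at its CH2 terminus (C11), forming C11–C12 and leaving the C9 configuration untouched; the excess reagent takes up the C6 hydroxyl proton.

Step 14
Reactants: 21 15-norlabd-13-ene-6β,9α,16-triol
Product: 22 (13S)-6β-hydroxy-9α,13-epoxylabdan-16,15-olide
Conditions: PdCl2 (10 mol %), CuCl2 (3 equiv), NaOAc (3 equiv), CO (1 atm), AcOH, rt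
Reagents that add atoms: carbon monoxide, [C-]#[O+]
Why: Proposed new method: the tertiary C9 hydroxyl should attack the alkene bound to divalent palladium at its internal carbon C13 (5-exo, Markovnikov), the resulting alkylpalladium at C14 has no β-hydrogen because C13 is fully substituted, so CO insertion follows and the acylpalladium is captured by the C16 hydroxyl to close the five-membered lactone, CuCl2 reoxidising zerovalent palladium; the closest known reaction type is the palladium-catalysed intramolecular alkoxycarbonylation of alkenols and its bicyclising variant on unsaturated diols, which gives fused lactones, whereas here the lactonising hydroxyl sits on the alkene substituent and the product is spiro; C13 should be set by the bulky palladium-bearing CH2 end taking the face of the forming oxolane next to C8 (a CH) and not the face next to quaternary C10.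

Step 15
Reactants: 22 (13S)-6β-hydroxy-9α,13-epoxylabdan-16,15-olide
Product: 23 target
Conditions: Ac2O, DMAP, Et3N, CH2Cl2, rt
Reagents that add atoms: acetic anhydride, CC(=O)OC(C)=O
Why: DMAP-catalysed acylation should acetylate the hindered axial 6β-hydroxyl, the only free hydroxyl left, under conditions too mild to open the β-alkoxy lactone by retro-oxa-Michael elimination.

**Compound list**

1 | 2-methylcyclohexane-1,3-dione | CC1C(=O)CCCC1=O | starting material
2 | allyl bromide | C=CCBr | starting material
3 | 2-methyl-2-(prop-2-en-1-yl)cyclohexane-1,3-dione | C=CCC1(C)C(=O)CCCC1=O | intermediate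
4 | (2S,3S)-3-hydroxy-2-methyl-2-(prop-2-en-1-yl)cyclohexan-1-one | C=CC[C@]1(C)C(=O)CCC[C@@H]1O | intermediate
5 | (2S,3S)-3-hydroxy-2,6-dimethyl-2-(prop-2-en-1-yl)cyclohexan-1-one, both C6 epimers | C=CC[C@]1(C)C(=O)C(C)CC[C@@H]1O | intermediate
6 | (2S)-2,4-dimethyl-2-(prop-2-en-1-yl)cyclohexane-1,3-dione, both C4 epimers | C=CC[C@]1(C)C(=O)C(C)CCC1=O | intermediate
7 | prenylmagnesium chloride | CC(C)=CC[Mg]Cl | starting material
8 | (2S)-3-hydroxy-2,6-dimethyl-3-(2-methylbut-3-en-2-yl)-2-(prop-2-en-1-yl)cyclohexan-1-one, epimers at C3 and C6 | C=CC[C@]1(C)C(=O)C(C)CCC1(O)C(C)(C)C=C | intermediate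
9 | (10S)-5-hydroxy-11,12,13,14,15,16-hexanorlabd-2-en-9-one, epimers at C5 and C8 (not isolated) | C1=CC[C@]2(C)C(=O)C(C)CCC2(O)C1(C)C | intermediate
10 | (10S)-5-hydroxy-11,12,13,14,15,16-hexanorlabdan-9-one, epimers at C5 and C8 | C1CC[C@]2(C)C(=O)C(C)CCC2(O)C1(C)C | intermediate
11 | (8R,10S)-11,12,13,14,15,16-hexanorlabd-5-en-9-one | C1CC[C@]2(C)C(=O)[C@H](C)CC=C2C1(C)C | intermediate
12 | (5S,6S,8R,10S)-11,12,13,14,15,16-hexanorlabdane-6α,9-diol, either C9 epimer | O[C@H]1C[C@@H](C)C(O)[C@@]2(C)CCCC(C)(C)[C@H]12 | intermediate
13 | (5S,8R,10S)-11,12,13,14,15,16-hexanorlabdane-6,9-dione | O=C1C[C@@H](C)C(=O)[C@@]2(C)CCCC(C)(C)[C@H]12 | intermediate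
14 | 6-(tert-butyldimethylsilyloxy)-11,12,13,14,15,16-hexanorlabd-6-en-9-one (not isolated) | CC(C)(C)[Si](C)(C)OC1=C[C@@H](C)C(=O)[C@@]2(C)CCCC(C)(C)[C@H]12 | intermediate
15 | 6-(tert-butyldimethylsilyloxy)-12,13,14,15,16-pentanorlabda-6,9(11)-diene (not isolated) | CC(C)(C)[Si](C)(C)OC1=C[C@@H](C)C(=C)[C@@]2(C)CCCC(C)(C)[C@H]12 | intermediate
16 | (5S,8R,10S)-12,13,14,15,16-pentanorlabd-9(11)-en-6-one | O=C1C[C@@H](C)C(=C)[C@@]2(C)CCCC(C)(C)[C@H]12 | intermediate
17 | (5S,6R,8R,10S)-12,13,14,15,16-pentanorlabd-9(11)-en-6β-ol | O[C@@H]1C[C@@H](C)C(=C)[C@@]2(C)CCCC(C)(C)[C@H]12 | intermediate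
18 | (5S,6R,8R,9R,10S)-9α,11-epoxy-12,13,14,15,16-pentanorlabdan-6β-ol | O[C@@H]1C[C@@H](C)[C@]3(CO3)[C@@]2(C)CCCC(C)(C)[C@H]12 | intermediate
19 | 2-methylprop-2-en-1-ol | CC(=C)CO | starting material
20 | lithium 2-(lithiomethyl)prop-2-en-1-olate (not isolated) | [Li]CC(=C)CO[Li] | intermediate
21 | 15-norlabd-13-ene-6β,9α,16-triol | O[C@@H]1C[C@@H](C)[C@](O)(CCC(=C)CO)[C@@]2(C)CCCC(C)(C)[C@H]12 | intermediate
22 | (13S)-6β-hydroxy-9α,13-epoxylabdan-16,15-olide | O[C@@H]1C[C@@H](C)[C@]2(CC[C@]3(COC(=O)C3)O2)[C@@]2(C)CCCC(C)(C)[C@H]12 | intermediate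
23 | (5S,6R,8R,9R,10S,13S)-6β-acetoxy-9α,13-epoxylabdan-16,15-olide | CC(=O)O[C@@H]1C[C@@H](C)[C@]2(CC[C@]3(COC(=O)C3)O2)[C@@]2(C)CCCC(C)(C)[C@H]12 | target

**Totals**

Total step count: 15. Longest linear sequence: 15 steps (from compound 1).

**Steps most likely to fail**

Step 14. The hindered tertiary C9 hydroxyl may attack the palladium-bound alkene too slowly, so that allylic oxidation or chlorination by CuCl2 competes, or the attack may show poor facial selectivity at C13. The fallback uses known chemistry, sets out from 18 and comes back at 22. Epoxide 18 is opened at C11 with (furan-3-ylmethyl)magnesium bromide and catalytic CuI to give the furan diol 15,16-epoxylabda-13(16),14-diene-6β,9α-diol F1. Photooxygenation of the furan (O2, rose bengal, light, iPr2NEt, −78 °C) should give the γ-hydroxybutenolide 6β,9α,16-trihydroxylabd-13-en-16,15-olide F2. Reduction with NaBH4 should give the butenolide 6β,9α-dihydroxylabd-13-en-16,15-olide F3. Base (DBU, CH2Cl2) then closes the oxolane by intramolecular oxa-Michael addition of the C9 hydroxyl to C13 under equilibrating conditions, giving 22.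

Step 8. The C5=C6 bond lies between two quaternary carbons, so hydroboration may stay incomplete, may occur in part from the β-face, or boron may migrate on heating. The fallback sets out from 11 and comes back at 13. Epoxidation of 11 with mCPBA from the α-face gives 5α,6α-epoxy-11,12,13,14,15,16-hexanorlabdan-9-one F4. Reductive opening with Cp2TiCl (trivalent titanium, made from Cp2TiCl2 and Zn) and 1,4-cyclohexadiene should cleave the C5–O bond to the tertiary radical and, after hydrogen atom transfer, give 6α-hydroxy-11,12,13,14,15,16-hexanorlabdan-9-one F5. Dess–Martin oxidation of F5 gives 13, in which C5 can equilibrate to the trans ring fusion.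

Step 10. The silyl enol ether may be cleaved or may scramble under the basic ylide conditions, or the doubly α-branched C9 ketone may react so slowly that methylenation occurs at C6 instead. The fallback sets out from 13 and comes back at 17; it reverses the order of the two operations. Reduction of 13 with LiAlH(OtBu)3 at low temperature should pick the C6 carbonyl, which has one unbranched α-carbon, over the C9 carbonyl and give 6β-hydroxy-11,12,13,14,15,16-hexanorlabdan-9-one F6. Methylenation of the remaining C9 ketone of F6 with excess Ph3P=CH2 (KOtBu, toluene, 90 °C) then gives 17.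

**Further compounds**

F1 | step 14 | 15,16-epoxylabda-13(16),14-diene-6β,9α-diol | O[C@@H]1C[C@@H](C)[C@](O)(CCc3ccoc3)[C@@]2(C)CCCC(C)(C)[C@H]12
F2 | step 14 | 6β,9α,16-trihydroxylabd-13-en-16,15-olide | O[C@@H]1C[C@@H](C)[C@](O)(CCC3=CC(=O)OC3O)[C@@]2(C)CCCC(C)(C)[C@H]12
F3 | step 14 | 6β,9α-dihydroxylabd-13-en-16,15-olide | O[C@@H]1C[C@@H](C)[C@](O)(CCC3=CC(=O)OC3)[C@@]2(C)CCCC(C)(C)[C@H]12
F4 | step 8 | 5α,6α-epoxy-11,12,13,14,15,16-hexanorlabdan-9-one | [C@H]13C[C@@H](C)C(=O)[C@@]2(C)CCCC(C)(C)[C@]12O3
F5 | step 8 | 6α-hydroxy-11,12,13,14,15,16-hexanorlabdan-9-one | O[C@H]1C[C@@H](C)C(=O)[C@@]2(C)CCCC(C)(C)[C@H]12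
F6 | step 10 | 6β-hydroxy-11,12,13,14,15,16-hexanorlabdan-9-one | O[C@@H]1C[C@@H](C)C(=O)[C@@]2(C)CCCC(C)(C)[C@H]12
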